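Numbering, used for every bicyclic intermediate: cyclopentane C1(CH3)–C2(OAc)–C3–C4(OH)(i-Pr)–C5 and cycloheptenone C5–C6(OCOAr)–C7=C8(CH3)–C9(=O)–C10–C1. β is the face of the C1 methyl group.
Retrosynthetic cuts, in order: the phenol silyl ether, the C9 carbonyl oxygen (allylic C–H), the C6 and C2 ester C–O bonds, C4–i-Pr, C8–CH3, and last the ring-fusion bond C1–C5, which is exchanged for C1–C6.
Enabling feature: C5 lies between the oxygen-bearing carbons C4 and C6, and C1 is 1,3-related to C5 through C6. A decalin (ring A C1–C6, ring B C1, C6–C10) with a hydroxyl on C6 and a leaving group on C5 therefore gives the 5-7 skeleton, the C6 carbonyl and an intact C4–O bond in one 1,2-shift of C1.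
Alignment decides which carbon moves: in the ring-fused 4β,5β-epoxy-6β-ol the C5–O bond is anti to C7, not to the endocyclic C6–C1 bond. That epoxide therefore only places O4 and O5 and is opened at C4; the 5β-oxygen, now free to sit equatorial on ring A and anti to C6–C1, leaves as a mesylate.
Forward order: both six-membered rings come from (S)-Wieland–Miescher ketone. Ring A is oxidised at C6, C5 and C4, step 9 turns the two rings into cyclopentane and cycloheptanone at once, and then C8–CH3, C4–i-Pr, the two esters and the C9 ketone follow.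
Stereochemistry: C1 comes from the starting ketone and is retained as the migrating carbon. C2 is set by hydride attack anti to the methyl, and C5 by inversion at the 5β-mesylate (placed through the β-epoxide, the 6β-OH and a hydroxyl-directed epoxidation). C4 is set by organocerium attack on the α face, and C6 by hydride delivery from the 4β-hydroxyl.

Key step: step 9

Remark on the chemistry: the reduction in step 13 only masks the C6 carbonyl and its stereocentre is erased in step 19. Compounds 20–25 are therefore drawn as the expected 6β epimer, and any 6α epimer would be carried along to the same enone 26.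

Step 1
Reactants: 1 (S)-Wieland–Miescher ketone
Product: 2 (4aS,5S)-5-hydroxy-4a-methyl-4,4a,5,6,7,8-hexahydronaphthalen-2(3H)-one (2β-hydroxy enone, OH cis to the angular methyl)
Conditions: NaBH4 (0.3 equiv), EtOH, 0 °C
Reagents that add atoms: none
Why: Chemoselective borohydride reduction of the isolated C2 ketone beside the less electrophilic enone, with hydride entering from the α face anti to the axial C1 methyl, so that the equatorial 2β-alcohol should result.

Step 2
Reactants: 2 2β-hydroxy enone; 3 ethylene glycol
Product: 4 2β-hydroxy-5(6)-ene 8,8-ethylene ketal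
Conditions: p-TsOH·H2O (cat.), benzene, reflux, Dean–Stark
Reagents that add atoms: none
Why: Acid-catalysed ketalisation of the enone, which as with steroidal 4-en-3-ones leaves the alkene deconjugated at C5=C6, the position needed to oxidise ring A.

Step 3
Reactants: 4 hydroxy ketal
Product: 5 2β-OTBS 5(6)-ene ketal
Conditions: TBSOTf, 2,6-lutidine, CH2Cl2, 0 °C
Reagents that add atoms: tert-butyldimethylsilyl triflate, CC(C)(C)[Si](C)(C)OS(=O)(=O)C(F)(F)F
Why: Standard silylation of a hindered secondary alcohol with the silyl triflate, in a buffered medium that leaves the dioxolane intact and gives an ether that lasts until step 18.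

Step 4
Reactants: 5 alkene ketal
Product: 7 5β,6β-epoxide (oxirane cis to the C1 methyl), via bromohydrin 6 (not isolated)
Conditions: NBS, acetone/H2O, 0 °C; then K2CO3, MeOH, rt
Reagents that add atoms: water, O
Why: Halohydrin formation and Williamson-type closure: the bromonium ion forms on the open α face, water opens it anti from the β face and the alkoxide displaces bromide with inversion, so the oxirane oxygen ends on the β face, opposite to what a peracid would give.

Step 5
Reactants: 7 5β,6β-epoxide
Product: 10 cis-fused 6β-hydroxy-4(5)-ene, via hydroxy selenide 8 (not isolated), via selenoxide 9 (not isolated)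
Conditions: PhSeSePh, NaBH4, EtOH, reflux; then 30% H2O2, THF, 0 °C → rt
Reagents that add atoms: none
Why: Epoxide-to-allylic-alcohol transposition by selenolate opening and selenoxide syn-elimination: PhSe− attacks the only secondary oxirane carbon C5 from the α face (trans-diaxial opening, possible in the flexible cis-decalin), the C6–O bond and its β configuration stay untouched, and the selenoxide can eliminate only towards C4 because C6 carries no hydrogen.

Step 6
Reactants: 10 tertiary allylic alcohol
Product: 11 cis-fused 4β,5β-epoxy-6β-ol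
Conditions: VO(acac)2 (cat.), t-BuOOH, CH2Cl2, 0 °C → rt
Reagents that add atoms: tert-butyl hydroperoxide, CC(C)(C)OO
Why: Hydroxyl-directed vanadium-catalysed epoxidation of an allylic alcohol, in which the metal-bound peroxide is delivered syn to the 6β-hydroxyl, which is also the convex face of the cis-decalin, so both new C–O bonds are β.

Step 7
Reactants: 11 epoxy alcohol; 12 4-methoxybenzyl alcohol
Product: 13 4α-(4-methoxybenzyloxy)-5β,6β-diol
Conditions: NaH, DMF, 90 °C
Reagents that add atoms: none
Why: SN2 opening of a 2,3-epoxy alcohol at the distal carbon (Fürst–Plattner trans-diaxial course): C5 is neopentyl and next to the alkoxide, so the benzylic alkoxide inverts C4 and leaves the 5β C–O bond intact, while a Payne shift is excluded because O6 is syn to the oxirane.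

Step 8
Reactants: 13 diol
Product: 14 5β-mesylate with free 6β-hydroxyl (precursor of the key step)
Conditions: MsCl, Et3N, CH2Cl2, −10 °C
Reagents that add atoms: methanesulfonyl chloride, CS(=O)(=O)Cl
Why: Sulfonylation through sulfene, which takes the only secondary hydroxyl and leaves the tertiary ring-fusion carbinol free.

Step 9
Reactants: 14 5β-mesyloxy-6β-ol
Product: 16 trans-fused hydroazulen-6-one with 2β-OTBS 4α-OPMB and 8,8-ethylene ketal, via aluminium alkoxide 15 (not isolated)
Conditions: Et2AlCl (2.5 equiv), CH2Cl2, −78 → −20 °C; cold aq. Rochelle salt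
Reagents that add atoms: none
Why: Et2AlCl turns the free 6β-hydroxyl into the chloro(ethyl)aluminium alkoxide 15 and further Lewis acid pulls on the mesylate, so C1 moves with its bonding pair from C6 to C5 while C6–O becomes the carbonyl, a concerted semipinacol (pinacol-type) rearrangement of a 2-sulfonyloxy alcohol, the reaction type known for turning hydronaphthalenes into hydroazulenes. No ring is closed by attack on a π bond: making C1–C5 and breaking C1–C6 in one suprafacial 1,2-alkyl shift (retention at C1) contracts ring A to the cyclopentane C1–C5 and inserts C5 into ring B, which grows to the cycloheptanone. The only new stereocentre, C5, is set by backside displacement of the 5β C–O bond, so H5 ends α and trans to the β methyl on C1. The shift needs C5–O anti to C6–C1, which holds in the chair–chair form with OMs and OPMB equatorial on ring A, an alignment a ring-fused 4,5-epoxide cannot reach. The flipped form (OMs axial and anti to C7) suffers CH3/OMs and C7/OPMB 1,3-diaxial contacts and would move a poorer primary carbon than quaternary C1, and C3, which is also anti, has no donor because O4 is an ether. The non-basic medium keeps H5, now α to the ketone, from epimerising and O4 from β-elimination.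

Step 10
Reactants: 16 keto ketal
Product: 17 trans-fused hydroazulene-6,8-dione
Conditions: 1 M HCl, THF, 0 °C → rt
Reagents that add atoms: water, O
Why: Acid hydrolysis of the dioxolane, which is easy for a β-keto ketal and mild enough for the hindered TBS ether and the PMB ether.

Step 11
Reactants: 17 1,3-diketone
Product: 18 8-triflyloxy-7-en-6-one
Conditions: Tf2O, Et3N, CH2Cl2, −78 °C
Reagents that add atoms: triflic anhydride, O=S(=O)(OS(=O)(=O)C(F)(F)F)C(F)(F)F
Why: O-sulfonylation of a cyclic 1,3-diketone to the vinylogous triflate, expected at the less hindered O8 because O6 is flanked by the C5 methine and the C4 ether.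

Step 12
Reactants: 18 β-triflyloxy enone
Product: 19 8-methyl-7-en-6-one
Conditions: Me2CuLi (MeLi, CuI), Et2O, −78 °C
Reagents that add atoms: lithium dimethylcuprate, [Li+].C[Cu-]C
Why: Cuprate addition–elimination on a β-triflyloxy enone, which puts the methyl group on C8 and fixes the alkene at C7=C8 without touching C5.

Step 13
Reactants: 19 enone
Product: 20 6β-allylic alcohol
Conditions: NaBH4, CeCl3·7H2O, MeOH, −40 °C
Reagents that add atoms: none
Why: Luche 1,2-reduction used to mask the C6 carbonyl, with hydride expected from the α face because the C1 methyl screens the β face.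

Step 14
Reactants: 20 allylic alcohol
Product: 21 2β,6β-bis-OTBS ether
Conditions: TBSOTf, 2,6-lutidine, CH2Cl2, 0 °C
Reagents that add atoms: tert-butyldimethylsilyl triflate, CC(C)(C)[Si](C)(C)OS(=O)(=O)C(F)(F)F
Why: Silylation with the silyl triflate gives a poor leaving group at C6, which is needed once C4 becomes a ketone.

Step 15
Reactants: 21 PMB ether
Product: 22 4α-alcohol
Conditions: DDQ, CH2Cl2/pH 7 buffer, 0 °C
Reagents that add atoms: none
Why: Oxidative cleavage of the electron-rich benzyl ether by DDQ, which is fast enough at 0 °C to spare the alkene and both silyl ethers.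

Step 16
Reactants: 22 4α-alcohol
Product: 23 cyclopentan-4-one
Conditions: Dess–Martin periodinane, CH2Cl2, 0 °C → rt
Reagents that add atoms: none
Why: Dess–Martin oxidation under near-neutral conditions, so the C5 stereocentre next to the new ketone and the two β-silyloxy groups are not disturbed.

Step 17
Reactants: 23 ketone
Product: 24 4β-hydroxy-4α-isopropyl compound
Conditions: i-PrMgCl, CeCl3 (anhydrous), THF, −78 °C
Reagents that add atoms: isopropylmagnesium chloride, CC(C)[Mg]Cl
Why: Organocerium 1,2-addition, whose low basicity suppresses enolisation, β-elimination and hydride transfer, with attack from the α face because the C1 methyl and the C2 silyl ether cover the β face, which places i-Pr α and OH β.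

Step 18
Reactants: 24 bis-silyl ether
Product: 25 2β,4β,6β-triol
Conditions: TBAF, THF, 50 °C
Reagents that add atoms: none
Why: Fluoride desilylation, chosen over acid because the C6 allylic oxygen with its methyl-substituted alkene would ionise easily.

Step 19
Reactants: 25 triol
Product: 26 2β,4β-dihydroxy-7-en-6-one
Conditions: MnO2 (activated), CH2Cl2, rt
Reagents that add atoms: none
Why: MnO2 oxidation is selective for the allylic carbinol, so C6 returns to the enone while the saturated C2 alcohol and the tertiary C4 alcohol stay.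

Step 20
Reactants: 26 dihydroxy enone
Product: 27 2β-acetate
Conditions: Ac2O, DMAP (cat.), pyridine, rt
Reagents that add atoms: acetic anhydride, CC(=O)OC(C)=O
Why: DMAP-catalysed acetylation of the only secondary hydroxyl, the hindered tertiary C4 alcohol being inert under these conditions.

Step 21
Reactants: 27 β-hydroxy enone
Product: 29 6α-allylic alcohol, via alkoxyborohydride 28 (not isolated)
Conditions: Me4NBH(OAc)3, MeCN/AcOH, −30 °C
Reagents that add atoms: none
Why: Evans–Saksena hydroxyl-directed reduction: the reagent does not reduce the enone by itself, exchanges one acetate for the 4β-hydroxyl and delivers hydride within a six-membered transition state to the β face of C6, which gives H6 β and the 6α-alcohol anti to O4.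

Step 22
Reactants: 30 4-hydroxybenzoic acid
Product: 32 4-(tert-butyldimethylsilyloxy)benzoic acid, via silyl ester 31 (not isolated)
Conditions: TBSCl (2.2 equiv), imidazole, DMF, rt; then AcOH, THF/H2O, rt
Reagents that add atoms: tert-butyldimethylsilyl chloride, CC(C)(C)[Si](C)(C)Cl
Why: Silylation of both acidic hydroxyls followed by selective hydrolysis of the far more labile silyl ester, which leaves the aryl silyl ether.

Step 23
Reactants: 29 6α-alcohol; 32 protected acid
Product: 33 6α-[4-(TBSO)benzoate]
Conditions: DCC, DMAP, CH2Cl2, rt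
Reagents that add atoms: none
Why: Steglich esterification with retention at C6, selective because the only other hydroxyl is the tertiary one at C4.

Step 24
Reactants: 33 allylic ester
Product: 34 7-en-9-one
Conditions: CrO3, 3,5-dimethylpyrazole, CH2Cl2, −20 °C
Reagents that add atoms: chromium trioxide, O=[Cr](=O)=O
Why: Allylic oxidation of a trisubstituted cycloalkene to the enone with the CrO3–dimethylpyrazole complex, directed to the ring methylene C9 because C6–H is deactivated by its acyloxy group and the primary C–H bonds of the methyl group react more slowly.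

Step 25
Reactants: 34 silyl-protected enone
Product: 35 target compound
Conditions: TBAF, AcOH, THF, 0 °C
Reagents that add atoms: none
Why: Buffered fluoride cleavage of the aryl silyl ether, which is much faster than any attack on the acetate, the benzoate or the enone.

Compound list
1 | (S)-Wieland–Miescher ketone | O=C1CCCC2=CC(=O)CC[C@]12C | starting material
2 | (4aS,5S)-5-hydroxy-4a-methyl-4,4a,5,6,7,8-hexahydronaphthalen-2(3H)-one (2β-OH) | O[C@H]1CCCC2=CC(=O)CC[C@]12C | intermediate
3 | ethylene glycol | OCCO | starting material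
4 | 2β-hydroxy-5(6)-ene 8,8-ethylene ketal | O[C@H]1CCC=C2CC3(OCCO3)CC[C@]12C | intermediate
5 | 2β-OTBS 5(6)-ene 8,8-ethylene ketal | CC(C)(C)[Si](C)(C)O[C@H]1CCC=C2CC3(OCCO3)CC[C@]12C | intermediate
6 | 6α-bromo-5β-hydroxy decalin (bromohydrin, not isolated) | CC(C)(C)[Si](C)(C)O[C@H]1CC[C@@H](O)[C@@]2(Br)CC3(OCCO3)CC[C@]12C | intermediate
7 | 5β,6β-epoxide | CC(C)(C)[Si](C)(C)O[C@H]1CC[C@H]2O[C@]23CC4(OCCO4)CC[C@]13C | intermediate
8 | 5α-phenylselanyl-6β-ol, cis-decalin (not isolated) | CC(C)(C)[Si](C)(C)O[C@H]1CC[C@H]([Se]c2ccccc2)[C@]3(O)CC4(OCCO4)CC[C@]13C | intermediate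
9 | selenoxide of 8 (not isolated) | CC(C)(C)[Si](C)(C)O[C@H]1CC[C@H]([Se](=O)c2ccccc2)[C@]3(O)CC4(OCCO4)CC[C@]13C | intermediate
10 | cis-fused 6β-hydroxy-4(5)-ene | CC(C)(C)[Si](C)(C)O[C@H]1CC=C[C@]2(O)CC3(OCCO3)CC[C@]12C | intermediate
11 | cis-fused 4β,5β-epoxy-6β-ol | CC(C)(C)[Si](C)(C)O[C@H]1C[C@H]2O[C@H]2[C@]3(O)CC4(OCCO4)CC[C@]13C | intermediate
12 | 4-methoxybenzyl alcohol | COc1ccc(CO)cc1 | starting material
13 | 4α-OPMB-5β,6β-diol | CC(C)(C)[Si](C)(C)O[C@H]1C[C@H](OCc2ccc(OC)cc2)[C@@H](O)[C@]3(O)CC4(OCCO4)CC[C@]13C | intermediate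
14 | 4α-OPMB-5β-mesyloxy-6β-ol (key-step precursor) | CC(C)(C)[Si](C)(C)O[C@H]1C[C@H](OCc2ccc(OC)cc2)[C@@H](OS(C)(=O)=O)[C@]3(O)CC4(OCCO4)CC[C@]13C | intermediate
15 | chloro(ethyl)aluminium 6β-alkoxide of 14 (not isolated) | CC(C)(C)[Si](C)(C)O[C@H]1C[C@H](OCc2ccc(OC)cc2)[C@@H](OS(C)(=O)=O)[C@]3(O[Al](Cl)CC)CC4(OCCO4)CC[C@]13C | intermediate
16 | trans-fused hydroazulen-6-one, 2β-OTBS, 4α-OPMB, 5α-H, 8,8-ethylene ketal (key-step product) | CC(C)(C)[Si](C)(C)O[C@H]1C[C@H](OCc2ccc(OC)cc2)[C@H]3C(=O)CC4(OCCO4)CC[C@]13C | intermediate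
17 | hydroazulene-6,8-dione | CC(C)(C)[Si](C)(C)O[C@H]1C[C@H](OCc2ccc(OC)cc2)[C@H]3C(=O)CC(=O)CC[C@]13C | intermediate
18 | 8-triflyloxy-7-en-6-one | CC(C)(C)[Si](C)(C)O[C@H]1C[C@H](OCc2ccc(OC)cc2)[C@H]3C(=O)C=C(OS(=O)(=O)C(F)(F)F)CC[C@]13C | intermediate
19 | 8-methyl-7-en-6-one | CC(C)(C)[Si](C)(C)O[C@H]1C[C@H](OCc2ccc(OC)cc2)[C@H]3C(=O)C=C(C)CC[C@]13C | intermediate
20 | 6β-allylic alcohol | CC(C)(C)[Si](C)(C)O[C@H]1C[C@H](OCc2ccc(OC)cc2)[C@H]3[C@@H](O)C=C(C)CC[C@]13C | intermediate
21 | 2β,6β-bis-OTBS, 4α-OPMB | CC(C)(C)[Si](C)(C)O[C@H]1C[C@H](OCc2ccc(OC)cc2)[C@H]3[C@@H](O[Si](C)(C)C(C)(C)C)C=C(C)CC[C@]13C | intermediate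
22 | 4α-alcohol | CC(C)(C)[Si](C)(C)O[C@H]1C[C@H](O)[C@H]3[C@@H](O[Si](C)(C)C(C)(C)C)C=C(C)CC[C@]13C | intermediate
23 | 4-ketone | CC(C)(C)[Si](C)(C)O[C@H]1CC(=O)[C@H]3[C@@H](O[Si](C)(C)C(C)(C)C)C=C(C)CC[C@]13C | intermediate
24 | 4β-hydroxy-4α-isopropyl bis-silyl ether | CC(C)(C)[Si](C)(C)O[C@H]1C[C@](O)(C(C)C)[C@H]3[C@@H](O[Si](C)(C)C(C)(C)C)C=C(C)CC[C@]13C | intermediate
25 | 2β,4β,6β-triol | O[C@H]1C[C@](O)(C(C)C)[C@H]3[C@@H](O)C=C(C)CC[C@]13C | intermediate
26 | 2β,4β-dihydroxy-7-en-6-one | O[C@H]1C[C@](O)(C(C)C)[C@H]2C(=O)C=C(C)CC[C@]12C | intermediate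
27 | 2β-acetoxy-4β-hydroxy-7-en-6-one | CC(=O)O[C@H]1C[C@](O)(C(C)C)[C@H]2C(=O)C=C(C)CC[C@]12C | intermediate
28 | tetramethylammonium 4β-alkoxy(diacetoxy)borohydride of 27 (not isolated) | CC(=O)O[C@H]1C[C@](O[BH-](OC(C)=O)OC(C)=O)(C(C)C)[C@H]2C(=O)C=C(C)CC[C@]12C.C[N+](C)(C)C | intermediate
29 | 2β-acetoxy-4β,6α-diol | CC(=O)O[C@H]1C[C@](O)(C(C)C)[C@H]2[C@H](O)C=C(C)CC[C@]12C | intermediate
30 | 4-hydroxybenzoic acid | OC(=O)c1ccc(O)cc1 | starting material
31 | TBS 4-(TBSO)benzoate (not isolated) | CC(C)(C)[Si](C)(C)Oc1ccc(cc1)C(=O)O[Si](C)(C)C(C)(C)C | intermediate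
32 | 4-(tert-butyldimethylsilyloxy)benzoic acid | CC(C)(C)[Si](C)(C)Oc1ccc(cc1)C(=O)O | intermediate
33 | 6α-[4-(TBSO)benzoate] of 29 | CC(=O)O[C@H]1C[C@](O)(C(C)C)[C@H]2[C@H](OC(=O)c3ccc(O[Si](C)(C)C(C)(C)C)cc3)C=C(C)CC[C@]12C | intermediate
34 | 9-oxo derivative of 33 | CC(=O)O[C@H]1C[C@](O)(C(C)C)[C@H]2[C@H](OC(=O)c3ccc(O[Si](C)(C)C(C)(C)C)cc3)C=C(C)C(=O)C[C@]12C | intermediate
35 | CNP0087181.7 | CC(=O)O[C@H]1C[C@](O)(C(C)C)[C@H]2[C@H](OC(=O)c3ccc(O)cc3)C=C(C)C(=O)C[C@]12C | target

Total step count: 25. Longest linear sequence: 24 (steps 1–21 and 23–25).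

Steps most likely to fail

Step 9. Ring A may react from the flipped chair, in which the mesylate is axial and C7 migrates instead of C1. The Lewis acid may also open the dioxolane or let the PMB ether take part. The fallback locks the alignment with a tether instead of relying on a conformational preference, and sets out from epoxy alcohol 11.
- KOH in aqueous DMSO at 100 °C opens the oxirane at C4 to the 4α,5β,6β-triol F1.
- SOCl2/Et3N (CH2Cl2, 0 °C) ties the two secondary hydroxyls into the trans-fused cyclic sulfite F2, and RuCl3 (cat.)/NaIO4 oxidises it to the cyclic sulfate F3.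
- A five-membered ring trans-fused to ring A can only span two equatorial positions. C5–O is therefore held anti to C6–C1, and the axial arrangement that would let C7 move is excluded.
- KHMDS (1 equiv, THF, −78 → 0 °C) forms the C6 alkoxide, C1 shifts, and the sulfate stays on O4 as the potassium sulfate monoester F4.
- H2SO4 (cat.) with one equivalent of water in THF frees the 4α-hydroxy ketone F5.
- 4-Methoxybenzyl trichloroacetimidate with La(OTf)3 (cat.) brings the sequence back to 16.

Step 5. The oxirane may open slowly or at the wrong carbon, because the selenolate must reach the neopentyl carbon C5 from the concave α face past the axial C10 methylene. The fallback bypasses epoxide 7 and sets out from alkene 5.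
- CrO3 with 3,5-dimethylpyrazole oxidises the allylic C4 methylene to the 5-en-4-one F6.
- Alkaline H2O2 (Weitz–Scheffer epoxidation, β-selective as with angularly methylated octalones) gives the 5β,6β-epoxy-4-ketone F7.
- Hydrazine hydrate with AcOH in MeOH forms the epoxy hydrazone F8, which loses nitrogen in a Wharton transposition and comes back to the route at allylic alcohol 10.

Step 24. Site selectivity or conversion may be poor in the C–H oxidation of an alkene deactivated by its allylic ester, with competing attack on the C8 methyl group. The fallback sets out from 33 and separates C–O bond formation from the oxidation level.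
- SeO2 (cat.)/t-BuOOH in CH2Cl2 (Riley oxidation, ene reaction then [2,3]-shift) hydroxylates the methylene on the more substituted alkene carbon and gives the 9-alcohol F9 as a mixture of C9 epimers.
- Dess–Martin periodinane converts both epimers into 34.

Further compounds
F1 | step 9 | 2β-OTBS 4α,5β,6β-triol 8,8-ethylene ketal (cis-decalin) | CC(C)(C)[Si](C)(C)O[C@H]1C[C@H](O)[C@@H](O)[C@]3(O)CC4(OCCO4)CC[C@]13C
F2 | step 9 | trans-fused 4α,5β-cyclic sulfite of F1 | CC(C)(C)[Si](C)(C)O[C@H]1C[C@@H]2OS(=O)O[C@H]2[C@]3(O)CC4(OCCO4)CC[C@]13C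
F3 | step 9 | trans-fused 4α,5β-cyclic sulfate of F1 | CC(C)(C)[Si](C)(C)O[C@H]1C[C@@H]2OS(=O)(=O)O[C@H]2[C@]3(O)CC4(OCCO4)CC[C@]13C
F4 | step 9 | potassium 4α-sulfate of the trans-fused hydroazulen-6-one | CC(C)(C)[Si](C)(C)O[C@H]1C[C@H](OS(=O)(=O)[O-])[C@H]3C(=O)CC4(OCCO4)CC[C@]13C.[K+]
F5 | step 9 | trans-fused 4α-hydroxyhydroazulen-6-one, 2β-OTBS, 8,8-ethylene ketal | CC(C)(C)[Si](C)(C)O[C@H]1C[C@H](O)[C@H]3C(=O)CC4(OCCO4)CC[C@]13C
F6 | step 5 | 2β-OTBS 5-en-4-one 8,8-ethylene ketal | CC(C)(C)[Si](C)(C)O[C@H]1CC(=O)C=C2CC3(OCCO3)CC[C@]12C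
F7 | step 5 | 5β,6β-epoxy-4-ketone | CC(C)(C)[Si](C)(C)O[C@H]1CC(=O)[C@H]2O[C@]23CC4(OCCO4)CC[C@]13C
F8 | step 5 | hydrazone of F7 | CC(C)(C)[Si](C)(C)O[C@H]1CC(=NN)[C@H]2O[C@]23CC4(OCCO4)CC[C@]13C
F9 | step 24 | 9-hydroxy derivative of 33 (C9 epimers) | CC(=O)O[C@H]1C[C@](O)(C(C)C)[C@H]2[C@H](OC(=O)c3ccc(O[Si](C)(C)C(C)(C)C)cc3)C=C(C)C(O)C[C@]12C
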